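Ring B is a cyclohexene whose C7=C8 double bond lies opposite the C5–C10 ring-fusion bond (drimane locants), the classical Diels–Alder retron; everything rests on cutting C5–C6 and C9–C10. One catalytic enantioselective [4+2] cycloaddition joins an acyclic (E)-2-methyl enal (C1, C10, C5, C4 plus an acetyl group for C3/C2) to a vinylallene (C6–C9, C11, C12). The (E)-alkene is translated suprafacially into the anti H-5/CH3-15 relationship that a ring A cycloalkene could never deliver, and the allene leaves C9 as an exocyclic methylene, so no endo/exo question arises. Aldol closure of ring A, reductive α-hydroxylation, ketone reduction, face-selective hydroboration and Mitsunobu etherification with umbelliferone follow.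

Key step: step 4

Remark on locants: C10 is the methyl-bearing fusion carbon (methyl = C15), C5 the fusion CH, C4 the gem-dimethyl carbon, C3 and C2 the carbinol carbons, C1 the ring A CH2, C6 the ring B CH2, C7=C8 the alkene (C12 = methyl on C8), C9 the CH bearing the CH2O carbon C11.
Remark on materials: 4-hydroxy-3,3-dimethylbutan-2-one is assumed to be purchasable; if not, it is one step from 3-methylbutan-2-one and paraformaldehyde in trifluoroacetic acid.

Step 1
Reactants: 1 4-hydroxy-3,3-dimethylbutan-2-one
Product: 2 2,2-dimethyl-3-oxobutanal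
Conditions: Dess–Martin periodinane, CH2Cl2, 0 °C to rt; used as a filtered solution
Reagents that add atoms: none
Why: Dess–Martin oxidation of a primary alcohol to a non-enolisable aldehyde (quaternary α-carbon), so neither over-oxidation nor aldol self-condensation is expected.

Step 2
Reactants: 2 2,2-dimethyl-3-oxobutanal; 3 2-(triphenylphosphoranylidene)propanal
Product: 4 (E)-2,4,4-trimethyl-5-oxohex-2-enal
Conditions: toluene, 90 °C
Reagents that add atoms: none
Why: Wittig olefination with a formyl-stabilised ylide should react only at the aldehyde (the ketone is neopentyl and less electrophilic) and give the (E)-2-methyl enal, with the tertiary alkyl group trans to CHO.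

Step 3
Reactants: 5 1-bromobut-2-yne; 6 vinylmagnesium bromide
Product: 7 3-methylpenta-1,2,4-triene
Conditions: CuBr·SMe2 (5 mol%), THF, −78 to 0 °C; taken up in pentane, THF washed out with water, used as a titrated solution
Reagents that add atoms: none
Why: Copper-catalysed SN2' substitution of a propargylic bromide by a vinyl Grignard reagent is a standard allene synthesis; attack at the methyl-bearing alkyne carbon should give the vinylallene, which has no stereocentre.

Step 4
Reactants: 4 (E)-2,4,4-trimethyl-5-oxohex-2-enal; 7 3-methylpenta-1,2,4-triene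
Product: 8 (1R,6S)-1,3-dimethyl-2-methylidene-6-(2-methyl-3-oxobutan-2-yl)cyclohex-3-ene-1-carbaldehyde
Conditions: (R)-1-(2-methylphenyl)-3,3-diphenyltetrahydro-1H,3H-pyrrolo[1,2-c][1,3,2]oxazaborole (20 mol%) protonated with Tf2NH, diene in threefold excess, CH2Cl2, −78 to −20 °C
Reagents that add atoms: none
Why: The protonated oxazaborolidine binds the formyl group of 4 (the hindered ketone stays free) and lowers the LUMO of the C5=C10 bond, which the s-cis diene unit C6=C7–C8=C9 of 7 (vinyl group plus proximal allene π bond) attacks in a concerted, asynchronous, suprafacial [4+2] cycloaddition. The closest known reaction type is the cationic oxazaborolidine-catalysed Diels–Alder reaction of 2-methylacroleins with acyclic dienes, combined with the established use of vinylallenes as 4π partners. Ring B is closed as a six-membered ring in one [4+2] event (C5–C6 leading, C9–C10 lagging), and the distal allene π bond survives as the exocyclic C9=C11 methylene. The relative configuration of the new stereocentres C5 and C10 (H-5 anti to CH3-15, so C1 and C4 on opposite faces) is fixed by the (E)-geometry of 4, and the absolute configuration by the catalyst, which must block the Re face at C10 so that the diene adds to the Si face; on the pre-transition-state model accepted for 2-substituted acroleins this should be the (R)-catalyst, and the antipode is equally available should the bulky β-substituent reverse the sense. The step needs regioselectivity (C6 to the β-carbon C5, the sp carbon C9 to the α-carbon C10), which the larger HOMO coefficient at the vinyl terminus of the vinylallene (the allene terminus acts as a 1-substituent and should outweigh the opposing bias of the C8 methyl) and the larger LUMO coefficient at the β-carbon of the complexed enal should secure, helped by the small steric demand of the sp carbon at the quaternary centre. Because C9 becomes sp2 there is no endo/exo issue; this is why the allene is used in place of an (E)-dienyl ether, whose endo adduct would put C11 on the wrong face.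

Step 5
Reactants: 8 (1R,6S)-1,3-dimethyl-2-methylidene-6-(2-methyl-3-oxobutan-2-yl)cyclohex-3-ene-1-carbaldehyde
Product: 10 (4aR,8aS)-1,1,4a,6-tetramethyl-5-methylidene-4a,5,8,8a-tetrahydronaphthalen-2(1H)-one, via aldol adduct 9 (not isolated)
Conditions: NaOMe, MeOH, rt to 50 °C
Reagents that add atoms: none
Why: Intramolecular aldol condensation in which only the acetyl CH3 (C2) can enolise and only the non-enolisable aldehyde C1 can accept, so 6-(enolexo)-exo-trig closure and E1cB dehydration should give the trans-fused enone without touching C5 or C10.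

Step 6
Reactants: 10 (4aR,8aS)-1,1,4a,6-tetramethyl-5-methylidene-4a,5,8,8a-tetrahydronaphthalen-2(1H)-one
Product: 12 (3S,4aR,8aS)-3-hydroxy-1,1,4a,6-tetramethyl-5-methylidene-3,4,4a,5,8,8a-hexahydronaphthalen-2(1H)-one, via potassium enolate 11 (not isolated)
Conditions: K[HB(sec-Bu)3] (1.1 equiv), THF, −78 °C; then 2-(benzenesulfonyl)-3-phenyloxaziridine, −78 to −40 °C; aq NH4Cl
Reagents that add atoms: potassium tri-sec-butylborohydride [K+].CCC(C)[BH-](C(C)CC)C(C)CC (counter-ion of 11); 2-(benzenesulfonyl)-3-phenyloxaziridine O=S(=O)(c1ccccc1)N1OC1c1ccccc1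
Why: Conjugate hydride delivery to C1 (attack at the carbonyl is blocked by the quaternary C4) should give the C2 enolate regiospecifically, and Davis oxidation on the face anti to the axial C10 and C4 methyl groups sets the equatorial C2 hydroxyl.

Step 7
Reactants: 12 (3S,4aR,8aS)-3-hydroxy-1,1,4a,6-tetramethyl-5-methylidene-3,4,4a,5,8,8a-hexahydronaphthalen-2(1H)-one
Product: 13 (2S,3S,4aR,8aS)-1,1,4a,6-tetramethyl-5-methylidene-1,2,3,4,4a,5,8,8a-octahydronaphthalene-2,3-diol
Conditions: NaBH4, MeOH, 0 °C
Reagents that add atoms: none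
Why: Borohydride reduction of the 4,4-dimethyl 3-ketone by axial hydride attack anti to the two axial methyl groups should give the equatorial C3 alcohol and hence the trans-diequatorial diol, as in the A-ring chemistry of 2-hydroxy-3-oxo triterpenoids.

Step 8
Reactants: 13 (2S,3S,4aR,8aS)-1,1,4a,6-tetramethyl-5-methylidene-1,2,3,4,4a,5,8,8a-octahydronaphthalene-2,3-diol
Product: 15 (2S,3S,4aR,5R,8aS)-5-(hydroxymethyl)-1,1,4a,6-tetramethyl-1,2,3,4,4a,5,8,8a-octahydronaphthalene-2,3-diol, via borane adduct 14 (not isolated)
Conditions: 9-BBN (4 equiv), THF, 0 to 50 °C; then NaOH, H2O2, 0 °C to rt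
Reagents that add atoms: 9-borabicyclo[3.3.1]nonane [H]B1C2CCCC1CCC2 (in 14); hydrogen peroxide OO
Why: Anti-Markovnikov hydroboration of the terminal C9=C11 bond (the trisubstituted C7=C8 bond is far slower with 9-BBN) should deliver hydrogen to C9 from the face opposite the axial C10 methyl, placing C11 cis to that methyl, and oxidation with retention then gives the primary alcohol.

Step 9
Reactants: 15 (2S,3S,4aR,5R,8aS)-5-(hydroxymethyl)-1,1,4a,6-tetramethyl-1,2,3,4,4a,5,8,8a-octahydronaphthalene-2,3-diol; 16 7-hydroxy-2H-chromen-2-one (umbelliferone)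
Product: 17 7-{[(1R,4aS,6S,7S,8aR)-6,7-dihydroxy-2,5,5,8a-tetramethyl-1,4,4a,5,6,7,8,8a-octahydronaphthalen-1-yl]methoxy}-2H-chromen-2-one
Conditions: PPh3, DIAD (1.1 equiv each), THF, 0 °C to rt
Reagents that add atoms: none
Why: Mitsunobu etherification in which the acidic phenol displaces the oxyphosphonium of the primary C11 alcohol by SN2, while the hindered secondary C2 and C3 hydroxyls should remain and no stereocentre is affected.

Compound list
1 | 4-hydroxy-3,3-dimethylbutan-2-one | CC(=O)C(C)(C)CO | starting material
2 | 2,2-dimethyl-3-oxobutanal | CC(=O)C(C)(C)C=O | intermediate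
3 | 2-(triphenylphosphoranylidene)propanal | CC(C=O)=P(c1ccccc1)(c1ccccc1)c1ccccc1 | starting material
4 | (E)-2,4,4-trimethyl-5-oxohex-2-enal | CC(=O)C(C)(C)/C=C(\C)C=O | intermediate
5 | 1-bromobut-2-yne | CC#CCBr | starting material
6 | vinylmagnesium bromide | C=C[Mg]Br | starting material
7 | 3-methylpenta-1,2,4-triene | C=C=C(C)C=C | intermediate
8 | (1R,6S)-1,3-dimethyl-2-methylidene-6-(2-methyl-3-oxobutan-2-yl)cyclohex-3-ene-1-carbaldehyde | CC1=CC[C@H](C(C)(C)C(C)=O)[C@@](C)(C=O)C1=C | intermediate
9 | (4aR,8aS)-4-hydroxy-1,1,4a,6-tetramethyl-5-methylidene-3,4,4a,5,8,8a-hexahydronaphthalen-2(1H)-one (aldol adduct, either C4 epimer) | CC1=CC[C@@H]2C(C)(C)C(=O)CC(O)[C@@]2(C)C1=C | intermediate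
10 | (4aR,8aS)-1,1,4a,6-tetramethyl-5-methylidene-4a,5,8,8a-tetrahydronaphthalen-2(1H)-one | CC1=CC[C@@H]2C(C)(C)C(=O)C=C[C@@]2(C)C1=C | intermediate
11 | potassium (4aR,8aS)-1,1,4a,6-tetramethyl-5-methylidene-1,4,4a,5,8,8a-hexahydronaphthalen-2-olate | CC1=CC[C@@H]2C(C)(C)C([O-])=CC[C@@]2(C)C1=C.[K+] | intermediate
12 | (3S,4aR,8aS)-3-hydroxy-1,1,4a,6-tetramethyl-5-methylidene-3,4,4a,5,8,8a-hexahydronaphthalen-2(1H)-one | CC1=CC[C@@H]2C(C)(C)C(=O)[C@@H](O)C[C@@]2(C)C1=C | intermediate
13 | (2S,3S,4aR,8aS)-1,1,4a,6-tetramethyl-5-methylidene-1,2,3,4,4a,5,8,8a-octahydronaphthalene-2,3-diol | CC1=CC[C@@H]2C(C)(C)[C@H](O)[C@@H](O)C[C@@]2(C)C1=C | intermediate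
14 | hydroboration adduct of 13: C11 bonded to the boron of a 9-borabicyclo[3.3.1]nonan-9-yl group, both hydroxyls as O-(9-borabicyclo[3.3.1]nonan-9-yl) borinates, ring configuration as in 15 | CC1=CC[C@@H]2C(C)(C)[C@H](OB3C4CCCC3CCC4)[C@@H](OB3C4CCCC3CCC4)C[C@@]2(C)[C@@H]1CB1C2CCCC1CCC2 | intermediate
15 | (2S,3S,4aR,5R,8aS)-5-(hydroxymethyl)-1,1,4a,6-tetramethyl-1,2,3,4,4a,5,8,8a-octahydronaphthalene-2,3-diol | CC1=CC[C@@H]2C(C)(C)[C@H](O)[C@@H](O)C[C@@]2(C)[C@@H]1CO | intermediate
16 | 7-hydroxy-2H-chromen-2-one (umbelliferone) | O=c1ccc2ccc(O)cc2o1 | starting material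
17 | 7-{[(1R,4aS,6S,7S,8aR)-6,7-dihydroxy-2,5,5,8a-tetramethyl-1,4,4a,5,6,7,8,8a-octahydronaphthalen-1-yl]methoxy}-2H-chromen-2-one | CC1=CC[C@@H]2C(C)(C)[C@H](O)[C@@H](O)C[C@@]2(C)[C@@H]1COc1ccc2ccc(=O)oc2c1 | target

Total step count: 9. Longest linear sequence: 8 (steps 1, 2, 4, 5, 6, 7, 8, 9 from compound 1); step 3 is the branch that supplies the diene.

Steps most likely to fail

Step 4. The cycloaddition may be too slow at the congested trisubstituted enal, so that the allene oligomerises under the acid. The catalyst may also discriminate the two enal faces poorly, or the C8 methyl may erode the orientation of addition. The fallback sets out from compound 4 and returns at compound 8. Acetalisation of the aldehyde of 4 with anti-pentane-2,4-diol of the required handedness (PPTS, benzene, water removal; the neopentyl ketone stays free) gives (E)-5-(trans-4,6-dimethyl-1,3-dioxan-2-yl)-3,3-dimethylhex-4-en-2-one F1. Ionisation with TMSOTf at −78 °C gives a tethered vinyl oxocarbenium ion, a far stronger and more polarised dienophile whose faces are differentiated by the chiral diol. Cycloaddition with 7 (ionic Diels–Alder reaction of a chiral α,β-unsaturated acetal) gives the cycloadduct acetal F2. Mild hydrolysis (PPTS, wet acetone) then gives 8. The diol is used as whichever enantiomer proves to give (1R,6S)-8.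

Step 6. Hydride may add to the carbonyl carbon instead of C1, or the enolate may add to the sulfonimine co-product instead of being hydroxylated. The fallback sets out from compound 10 and returns at compound 12. RhCl(PPh3)3-catalysed 1,4-hydrosilylation with Et3SiH gives the triethylsilyl enol ether F3. Rubottom oxidation with dimethyldioxirane (1 equiv, acetone/CH2Cl2, −78 °C), where the electron-rich enol ether should react ahead of the diene and on the face anti to the axial methyls, gives after silyl migration the 3-(triethylsilyloxy) ketone F4. HF·pyridine then frees 12.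

Step 9. The Mitsunobu betaine may engage the vicinal diol (cyclic phosphorane, aryl ether at C2), or substitution at the β-branched C11 may be too slow to compete. The fallback sets out from compound 13 and returns at compound 17. Acetylation (Ac2O, DMAP, pyridine) gives the diacetate F5. Hydroboration (9-BBN, then NaBO3·4H2O to spare the esters) gives the primary alcohol diacetate F6. Mitsunobu etherification with 16, now with a single free hydroxyl, gives the aryl ether diacetate F7, and methanolysis (K2CO3, MeOH, rt) gives 17.

Further compounds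
F1 | step 4 | (E)-5-(trans-4,6-dimethyl-1,3-dioxan-2-yl)-3,3-dimethylhex-4-en-2-one (pentane-2,4-diol acetal of 4; the SMILES of F1 and F2 omit the configuration of the diol) | CC1CC(C)OC(O1)/C(C)=C/C(C)(C)C(C)=O
F2 | step 4 | 2-[(1R,6S)-1,3-dimethyl-2-methylidene-6-(2-methyl-3-oxobutan-2-yl)cyclohex-3-en-1-yl]-trans-4,6-dimethyl-1,3-dioxane | CC1=CC[C@H](C(C)(C)C(C)=O)[C@@](C)(C2OC(C)CC(C)O2)C1=C
F3 | step 6 | triethyl{[(4aR,8aS)-1,1,4a,6-tetramethyl-5-methylidene-1,4,4a,5,8,8a-hexahydronaphthalen-2-yl]oxy}silane | CC1=CC[C@@H]2C(C)(C)C(O[Si](CC)(CC)CC)=CC[C@@]2(C)C1=C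
F4 | step 6 | (3S,4aR,8aS)-1,1,4a,6-tetramethyl-5-methylidene-3-(triethylsilyloxy)-3,4,4a,5,8,8a-hexahydronaphthalen-2(1H)-one | CC1=CC[C@@H]2C(C)(C)C(=O)[C@@H](O[Si](CC)(CC)CC)C[C@@]2(C)C1=C
F5 | step 9 | (2S,3S,4aR,8aS)-1,1,4a,6-tetramethyl-5-methylidene-1,2,3,4,4a,5,8,8a-octahydronaphthalene-2,3-diyl diacetate | CC1=CC[C@@H]2C(C)(C)[C@H](OC(C)=O)[C@@H](OC(C)=O)C[C@@]2(C)C1=C
F6 | step 9 | (2S,3S,4aR,5R,8aS)-5-(hydroxymethyl)-1,1,4a,6-tetramethyl-1,2,3,4,4a,5,8,8a-octahydronaphthalene-2,3-diyl diacetate | CC1=CC[C@@H]2C(C)(C)[C@H](OC(C)=O)[C@@H](OC(C)=O)C[C@@]2(C)[C@@H]1CO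
F7 | step 9 | (2S,3S,4aR,5R,8aS)-1,1,4a,6-tetramethyl-5-{[(2-oxo-2H-chromen-7-yl)oxy]methyl}-1,2,3,4,4a,5,8,8a-octahydronaphthalene-2,3-diyl diacetate | CC1=CC[C@@H]2C(C)(C)[C@H](OC(C)=O)[C@@H](OC(C)=O)C[C@@]2(C)[C@@H]1COc1ccc2ccc(=O)oc2c1
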